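Prostanoid numbering is used: C1 is the ester carbon, C7 the acetoxy carbon, C8–C12 the ring. The plan reads C9(=O)–C8–C7–O as an aldol retron. C8 is the only enolisable carbon of the cross-conjugated 2-bromocyclopentenone ring and lies next to the C12 tertiary carbinol. In the key step the unprotected bromo hydroxy enone is doubly deprotonated. The alkoxide–enolate dianion, which cannot expel the C12 oxygen, adds to methyl (Z)-7-oxohept-5-enoate. One operation joins both halves and sets C7 and C8 under control of C12, without protecting groups. The ring half comes from (R)-4-silyloxycyclopentenone, the enal from a Z-retentive cross-metathesis.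

Key step: step 10

Remark: 3 is assumed to be bought enantiopure. The minor carbinol epimer from step 2 has to be removed by chromatography, because after step 4 it would give the enantiomeric ring half.

Step 1
Reactants: 1 (Z)-oct-2-en-1-ol
Product: 2 (Z)-1-chlorooct-2-ene
Conditions: NCS, Me2S, CH2Cl2, −20 to 0 °C
Reagents that add atoms: N-chlorosuccinimide O=C1CCC(=O)N1Cl
Why: Corey–Kim-type chlorination, in which chloride displaces the alkoxysulfonium group at the primary carbon by SN2, so neither allylic transposition nor Z to E isomerisation is expected.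

Step 2
Reactants: 2 (Z)-1-chlorooct-2-ene; 3 (R)-4-(tert-butyldimethylsilyloxy)cyclopent-2-en-1-one
Product: 5 (1S,4R)-4-(tert-butyldimethylsilyloxy)-1-[(Z)-oct-2-en-1-yl]cyclopent-2-en-1-ol (OH and OTBS cis), via (Z)-oct-2-enylbarium chloride 4 (not isolated)
Conditions: BaI2, lithium biphenylide (2 equiv), THF, rt; 2, −78 °C; 3, −78 °C; aq NH4Cl
Reagents that add atoms: none
Why: Allylbarium 1,2-addition, in which allylic barium reagents made from activated barium at −78 °C keep their Z geometry and attack the carbonyl carbon of enones through their unsubstituted α-carbon, and approach anti to the C4 silyloxy group sets the tertiary carbinol (future C12) as S.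

Step 3
Reactants: 5 (1S,4R)-4-(tert-butyldimethylsilyloxy)-1-[(Z)-oct-2-en-1-yl]cyclopent-2-en-1-ol
Product: 6 (1S,4R)-1-[(Z)-oct-2-en-1-yl]cyclopent-2-ene-1,4-diol (cis diol)
Conditions: TBAF, AcOH (1:1), THF, rt
Reagents that add atoms: none
Why: Fluoride-mediated silyl ether cleavage, buffered with acetic acid so that the ionisable bis-allylic diol meets neither strong base nor strong acid, and no stereocentre is touched.

Step 4
Reactants: 6 (1S,4R)-1-[(Z)-oct-2-en-1-yl]cyclopent-2-ene-1,4-diol
Product: 7 (S)-4-hydroxy-4-[(Z)-oct-2-en-1-yl]cyclopent-2-en-1-one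
Conditions: MnO2, CH2Cl2, rt
Reagents that add atoms: none
Why: Chemoselective allylic oxidation with MnO2, in which only the secondary allylic alcohol can react, the tertiary carbinol and the isolated Z-alkene are inert, and the auxiliary carbinol stereocentre is erased as planned.

Step 5
Reactants: 7 (S)-4-hydroxy-4-[(Z)-oct-2-en-1-yl]cyclopent-2-en-1-one
Product: 8 (1S,4S,5R)-4-hydroxy-4-[(Z)-oct-2-en-1-yl]-6-oxabicyclo[3.1.0]hexan-2-one (epoxide oxygen cis to the hydroxyl)
Conditions: 30% H2O2, cat. NaOH, MeOH, −10 to 0 °C, short contact time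
Reagents that add atoms: hydrogen peroxide OO
Why: Weitz–Scheffer nucleophilic epoxidation, in which hydroperoxide attacks only the electron-poor enone C=C and spares the isolated Z-alkene, addition anti to the octenyl CH2 (syn to the hydroxyl) should give the cis hydroxy epoxide, and both new centres are erased in step 7.

Step 6
Reactants: 8 (1S,4S,5R)-4-hydroxy-4-[(Z)-oct-2-en-1-yl]-6-oxabicyclo[3.1.0]hexan-2-one
Product: 9 (2R,3S,4S)-2-bromo-3,4-dihydroxy-4-[(Z)-oct-2-en-1-yl]cyclopentan-1-one
Conditions: LiBr, AcOH, THF, 0 °C to rt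
Reagents that add atoms: lithium bromide [Li+].[Br-]
Why: Regioselective halide opening of an α,β-epoxy ketone, in which bromide attacks with inversion at the carbonyl-activated α-carbon (future C10) because the β-carbon is neopentyl-like next to the quaternary carbinol, under conditions too mild to add HBr to the alkene.

Step 7
Reactants: 9 (2R,3S,4S)-2-bromo-3,4-dihydroxy-4-[(Z)-oct-2-en-1-yl]cyclopentan-1-one
Product: 11 (S)-2-bromo-4-hydroxy-4-[(Z)-oct-2-en-1-yl]cyclopent-2-en-1-one, via secondary mesylate 10 (not isolated)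
Conditions: MsCl, Et3N, CH2Cl2, −20 to 0 °C
Reagents that add atoms: none
Why: Selective mesylation of the secondary alcohol followed by E1cB elimination, in which the proton on the brominated α-carbon is the most acidic one, so loss of mesylate gives the 2-bromo enone while the unreactive tertiary C12 hydroxyl stays in place.

Step 8
Reactants: 12 methyl hex-5-enoate; 13 (Z)-but-2-ene-1,4-diol
Product: 14 methyl (Z)-7-hydroxyhept-5-enoate
Conditions: Ru catechodithiolate NHC carbene catalyst (5 mol %), THF, 22 °C
Reagents that add atoms: none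
Why: Stereoretentive (Z-selective) olefin cross-metathesis, in which Ru dithiolate catalysts transfer the Z geometry of the butenediol partner to the new disubstituted alkene and tolerate ester and hydroxyl groups.

Step 9
Reactants: 14 methyl (Z)-7-hydroxyhept-5-enoate
Product: 15 methyl (Z)-7-oxohept-5-enoate
Conditions: TEMPO (10 mol %), PhI(OAc)2, MeCN/pH 7 buffer, 0 °C; used at once
Reagents that add atoms: none
Why: TEMPO/PhI(OAc)2 (Piancatelli–Margarita) oxidation, in which the buffered oxoammonium oxidation of a Z-allylic alcohol stops at the aldehyde and is of the type that preserves Z geometry.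

Step 10
Reactants: 11 (S)-2-bromo-4-hydroxy-4-[(Z)-oct-2-en-1-yl]cyclopent-2-en-1-one; 15 methyl (Z)-7-oxohept-5-enoate
Product: 18 methyl (5Z,7S)-7-{(1R,2S)-4-bromo-2-hydroxy-2-[(Z)-oct-2-en-1-yl]-5-oxocyclopent-3-en-1-yl}-7-hydroxyhept-5-enoate, via dilithium alkoxide-enolate 16 (not isolated), via dilithium aldolate 17 (not isolated)
Conditions: 11 added to LDA (2.2 equiv), THF, −78 °C; 15, −78 °C; AcOH/THF quench at −78 °C
Reagents that add atoms: none
Why: The first equivalent of LDA gives the C12 lithium alkoxide and the second removes a C8 proton, so dianion 16 forms and, unlike a silyloxy or acyloxy enolate, cannot expel the C12 oxygen to give a cyclopentadienone; its C8 carbon then adds to the aldehyde carbon of 15 in a lithium-closed aldol addition. The closest known reaction types are Fráter–Seebach-type β-alkoxide enolate dianion chemistry and the LDA aldol of 4-oxygenated 4-alkylcyclopent-2-enones with enals. No ring is closed. C8 is controlled by C12: the aldehyde oxygen is held by the lithium ions on the C9 enolate and C12 alkoxide oxygens and the aldehyde enters on the oxygen-bearing face, anti to the larger octenyl CH2, which places the new chain trans to the octenyl chain (8R). C7 is controlled by the fixed E(O) geometry of the ring enolate in a Zimmerman–Traxler chair with the alkenyl group equatorial, which gives the anti aldol (7S). The step needs site-selective enolisation, 1,2- rather than 1,4-addition and survival of both Z-alkenes, the vinyl bromide and the ester: C10 and C12 carry no hydrogen so only C8 can be deprotonated, the hard lithium enolate attacks the aldehyde carbon, and −78 °C with a cold acetic acid quench suppresses retro-aldol, dehydration and Z to E isomerisation.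

Step 11
Reactants: 18 methyl (5Z,7S)-7-{(1R,2S)-4-bromo-2-hydroxy-2-[(Z)-oct-2-en-1-yl]-5-oxocyclopent-3-en-1-yl}-7-hydroxyhept-5-enoate
Product: 19 7-acetoxy-7,8-dihydrobromovulone I, methyl (5Z,7S)-7-acetoxy-7-{(1R,2S)-4-bromo-2-hydroxy-2-[(Z)-oct-2-en-1-yl]-5-oxocyclopent-3-en-1-yl}hept-5-enoate
Conditions: Ac2O (1.5 equiv), pyridine, CH2Cl2, 0 °C
Reagents that add atoms: acetic anhydride CC(=O)OC(C)=O
Why: Chemoselective acetylation, in which the secondary allylic C7 alcohol is acylated with retention while the hindered tertiary C12 alcohol is inert without DMAP, and the weak base and low temperature avoid E1cB loss of the new β-acetoxy group.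

Compound list
1 | (Z)-oct-2-en-1-ol | CCCCC/C=C\CO | starting material
2 | (Z)-1-chlorooct-2-ene | CCCCC/C=C\CCl | intermediate
3 | (R)-4-(tert-butyldimethylsilyloxy)cyclopent-2-en-1-one | O=C1C=C[C@H](O[Si](C)(C)C(C)(C)C)C1 | starting material
4 | (Z)-oct-2-enylbarium chloride | CCCCC/C=C\C[Ba]Cl | intermediate
5 | (1S,4R)-4-(tert-butyldimethylsilyloxy)-1-[(Z)-oct-2-en-1-yl]cyclopent-2-en-1-ol | CCCCC/C=C\C[C@@]1(O)C=C[C@H](O[Si](C)(C)C(C)(C)C)C1 | intermediate
6 | (1S,4R)-1-[(Z)-oct-2-en-1-yl]cyclopent-2-ene-1,4-diol | CCCCC/C=C\C[C@@]1(O)C=C[C@H](O)C1 | intermediate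
7 | (S)-4-hydroxy-4-[(Z)-oct-2-en-1-yl]cyclopent-2-en-1-one | CCCCC/C=C\C[C@@]1(O)C=CC(=O)C1 | intermediate
8 | (1S,4S,5R)-4-hydroxy-4-[(Z)-oct-2-en-1-yl]-6-oxabicyclo[3.1.0]hexan-2-one | CCCCC/C=C\C[C@@]1(O)[C@@H]2O[C@@H]2C(=O)C1 | intermediate
9 | (2R,3S,4S)-2-bromo-3,4-dihydroxy-4-[(Z)-oct-2-en-1-yl]cyclopentan-1-one | CCCCC/C=C\C[C@@]1(O)[C@H](O)[C@@H](Br)C(=O)C1 | intermediate
10 | (2R,3S,4S)-2-bromo-4-hydroxy-3-(methylsulfonyloxy)-4-[(Z)-oct-2-en-1-yl]cyclopentan-1-one | CCCCC/C=C\C[C@@]1(O)[C@H](OS(C)(=O)=O)[C@@H](Br)C(=O)C1 | intermediate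
11 | (S)-2-bromo-4-hydroxy-4-[(Z)-oct-2-en-1-yl]cyclopent-2-en-1-one | CCCCC/C=C\C[C@@]1(O)C=C(Br)C(=O)C1 | intermediate
12 | methyl hex-5-enoate | C=CCCCC(=O)OC | starting material
13 | (Z)-but-2-ene-1,4-diol | OC/C=C\CO | starting material
14 | methyl (Z)-7-hydroxyhept-5-enoate | COC(=O)CCC/C=C\CO | intermediate
15 | methyl (Z)-7-oxohept-5-enoate | COC(=O)CCC/C=C\C=O | intermediate
16 | dilithium alkoxide-enolate of 11 | CCCCC/C=C\C[C@@]1([O-])C=C(Br)C([O-])=C1.[Li+].[Li+] | intermediate
17 | dilithium aldolate of 18 | CCCCC/C=C\C[C@@]1([O-])C=C(Br)C(=O)[C@@H]1[C@H](/C=C\CCCC(=O)OC)[O-].[Li+].[Li+] | intermediate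
18 | methyl (5Z,7S)-7-{(1R,2S)-4-bromo-2-hydroxy-2-[(Z)-oct-2-en-1-yl]-5-oxocyclopent-3-en-1-yl}-7-hydroxyhept-5-enoate | CCCCC/C=C\C[C@@]1(O)C=C(Br)C(=O)[C@@H]1[C@H](/C=C\CCCC(=O)OC)O | intermediate
19 | 7-acetoxy-7,8-dihydrobromovulone I | CCCCC/C=C\C[C@@]1(O)C=C(Br)C(=O)[C@@H]1[C@H](/C=C\CCCC(=O)OC)OC(C)=O | target

Total step count: 11
Longest linear sequence: 9 (steps 1–7, 10, 11)

Steps most likely to fail

Step 10 (key step). The aggregated dilithio species may show poor facial or C7 selectivity. The C12 alkoxide may open by retro-aldol before the second deprotonation. The enal may isomerise from Z to E under base. The fallback sets out from 11 and comes back at 19. The hydroxyl is capped with TESOTf/2,6-lutidine to give the C12 triethylsilyl ether F1. This is enolised softly with c-Hex2BCl/Et3N in Et2O at −78 °C. The dicyclohexylboron enolate adds to 15 through a tight boron chair, with non-oxidative work-up, to give the silyl-protected anti aldol F2. Ac2O/pyridine gives the silyl-protected acetate F3, and HF·pyridine in THF removes the silyl group to reach 19.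

Step 2. The allylbarium reagent may lose α-regioselectivity or Z geometry. The silyloxy enone may be enolised and undergo β-elimination. Discrimination between the two ketone faces may be weak. The fallback sets out from 3 and comes back at 5. Barbier addition of propargyl bromide with zinc in THF, again anti to the silyloxy group, gives the homopropargylic carbinol F4. Double lithiation with n-BuLi in THF/DMPU and C-alkylation with 1-iodopentane gives the oct-2-ynyl carbinol F5. Lindlar semihydrogenation, carried out before any bromine is present, gives 5.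

Step 5. Base may open the β-hydroxy ketone by retro-aldol, which would erode the configuration at C12. Peroxide addition next to the quaternary centre may also be sluggish. The fallback sets out from 6 and comes back at 8, bypassing steps 4 and 5. Hydroxyl-directed epoxidation of the ring alkene with VO(acac)2/t-BuOOH in CH2Cl2 gives the all-cis epoxy diol F6. Dess–Martin oxidation of its secondary alcohol gives 8 without any basic step.

Further compounds
F1 | step 10 | (S)-2-bromo-4-[(Z)-oct-2-en-1-yl]-4-(triethylsilyloxy)cyclopent-2-en-1-one | CCCCC/C=C\C[C@@]1(O[Si](CC)(CC)CC)C=C(Br)C(=O)C1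
F2 | step 10 | methyl (5Z,7S)-7-{(1R,2S)-4-bromo-2-[(Z)-oct-2-en-1-yl]-5-oxo-2-(triethylsilyloxy)cyclopent-3-en-1-yl}-7-hydroxyhept-5-enoate | CCCCC/C=C\C[C@@]1(O[Si](CC)(CC)CC)C=C(Br)C(=O)[C@@H]1[C@H](/C=C\CCCC(=O)OC)O
F3 | step 10 | methyl (5Z,7S)-7-acetoxy-7-{(1R,2S)-4-bromo-2-[(Z)-oct-2-en-1-yl]-5-oxo-2-(triethylsilyloxy)cyclopent-3-en-1-yl}hept-5-enoate | CCCCC/C=C\C[C@@]1(O[Si](CC)(CC)CC)C=C(Br)C(=O)[C@@H]1[C@H](/C=C\CCCC(=O)OC)OC(C)=O
F4 | step 2 | (1S,4R)-4-(tert-butyldimethylsilyloxy)-1-(prop-2-yn-1-yl)cyclopent-2-en-1-ol | C#CC[C@@]1(O)C=C[C@H](O[Si](C)(C)C(C)(C)C)C1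
F5 | step 2 | (1S,4R)-4-(tert-butyldimethylsilyloxy)-1-(oct-2-yn-1-yl)cyclopent-2-en-1-ol | CCCCCC#CC[C@@]1(O)C=C[C@H](O[Si](C)(C)C(C)(C)C)C1
F6 | step 5 | 2-[(Z)-oct-2-en-1-yl]-6-oxabicyclo[3.1.0]hexane-2,4-diol, epoxide oxygen cis to both hydroxyls, carbinol centres as in 6 | CCCCC/C=C\C[C@@]1(O)[C@@H]2O[C@@H]2[C@H](O)C1
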